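**Retrosynthetic overview**
- Last, three MOM ethers are removed. The C6–C(=O) bond of the benzophenone is cut back to a 6-lithiochromene (C6–H lies between two MOM ethers) and 3-(methoxymethoxy)benzaldehyde, with oxidation of the carbinol.
- Key disconnection: the 2H-pyran ring (C3=C4 and O1–C2) and the C8–prenyl bond are taken apart together. This leads to an ortho-(1,1-dimethylallyloxy)benzaldehyde and 2-methylprop-1-enylboronic acid. Forward, Claisen shift, borono-Mannich alkenyl transfer, amine loss and oxa-6π closure run in one flask.
- Enabling feature: O1 sits on C8a, between C8 (prenyl-bearing) and C4a (carrying C4), and O1=C8a–C4a=C4–C3=C2(CH3)2 is a 1-oxatriene pattern. The oxygen that first carries the C5 allyl unit passes it to C8 and is freed exactly where boron binding and ring closure need a phenol. The oxygens on C5 and C7 stay MOM-capped.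
- The precursor comes from symmetric 2,4,6-trihydroxybenzaldehyde (bis-MOM protection leaves one hydrogen-bonded OH, then propargylation and semi-hydrogenation), so no regiochemical choice arises.
- Ring order: the benzene rings A and B are bought; the pyran ring is the only ring formed (step 4).

Key step: step 4

Remark: the target has no stereocentre and no stereogenic double bond, so no stereocontrol is needed. The five starting materials in the compound list are taken as purchased.

**Route**

Step 1
Reactants: 1 2,4,6-trihydroxybenzaldehyde; 2 chloromethyl methyl ether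
Product: 3 2-hydroxy-4,6-bis(methoxymethoxy)benzaldehyde
Conditions: MOMCl (2.1 equiv), iPr2NEt, CH2Cl2, 0 °C to rt
Reagents that add atoms: chloromethyl methyl ether, COCCl
Why: MOM protection (Williamson-type O-alkylation) caps the para hydroxyl and one of the two equivalent ortho hydroxyls, while the last one stays locked in the hydrogen bond to the formyl group, so the symmetry of 1 should give a single bis-ether with exactly one free phenol.

Step 2
Reactants: 3 2-hydroxy-4,6-bis(methoxymethoxy)benzaldehyde; 4 3-chloro-3-methylbut-1-yne
Product: 5 2,4-bis(methoxymethoxy)-6-[(2-methylbut-3-yn-2-yl)oxy]benzaldehyde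
Conditions: 4 (1.8 equiv), DBU, CuCl2·2H2O (1 mol%), MeCN, 0 °C to rt
Reagents that add atoms: 3-chloro-3-methylbut-1-yne, C#CC(C)(C)Cl
Why: Copper-catalysed propargylic etherification of a phenol with a tertiary propargylic chloride, the usual entry to aryl 1,1-dimethylpropargyl ethers, should alkylate the only free hydroxyl of 3 at the tertiary carbon.

Step 3
Reactants: 5 2,4-bis(methoxymethoxy)-6-[(2-methylbut-3-yn-2-yl)oxy]benzaldehyde
Product: 6 2,4-bis(methoxymethoxy)-6-[(2-methylbut-3-en-2-yl)oxy]benzaldehyde
Conditions: H2 (1 atm), Pd/CaCO3 poisoned with Pb(OAc)2 (Lindlar catalyst), quinoline, EtOAc, rt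
Reagents that add atoms: none
Why: Lindlar semi-hydrogenation should reduce the terminal alkyne to the vinyl group and leave the aldehyde, the MOM acetals and the aryl ether untouched.

Step 4
Reactants: 6 2,4-bis(methoxymethoxy)-6-[(2-methylbut-3-en-2-yl)oxy]benzaldehyde; 7 (2-methylprop-1-en-1-yl)boronic acid
Product: 11 5,7-bis(methoxymethoxy)-2,2-dimethyl-8-(3-methylbut-2-en-1-yl)-2H-chromene, via salicylaldehyde 8 (not isolated), via aminophenol 9 (not isolated), via ortho-quinone methide 10 (not isolated)
Conditions: PhMe, 110 °C; then, same flask, Bn2NH (0.5 equiv), 7 (1.5 equiv), 90 °C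
Reagents that add atoms: (2-methylprop-1-en-1-yl)boronic acid, CC(C)=CB(O)O
Why: Heating first drives the aromatic Claisen rearrangement of the aryl 1,1-dimethylallyl ether: the [3,3] shift delivers the allyl unit with allylic inversion to C3 of the benzaldehyde (the future C8), and rearomatisation gives salicylaldehyde 8 with the prenyl group in place and the phenol freed next to the formyl group. After addition of Bn2NH and 7, the aldehyde condenses to an iminium ion, the phenoxide binds boron, and the boronate passes its 2-methylprop-1-enyl group intramolecularly to the iminium carbon (Petasis borono-Mannich reaction), forming the future C4–C3 bond in aminophenol 9. At 90 °C the electron-rich ortho-aminobenzyl phenol should expel Bn2NH, which re-enters the cycle, to give ortho-quinone methide 10, a 1-oxatriene that closes by thermal oxa-6π electrocyclisation to the six-membered 2H-pyran ring, forming the O1–C2 bond and restoring the arene. The closest known reaction types are the Claisen rearrangement of aryl 1,1-dimethylallyl ethers to ortho-prenyl phenols and the amine-promoted condensation of salicylaldehydes with alkenylboronic acids to 2H-chromenes, here run one after the other in one flask. No stereocentre is created, since C2 carries two methyl groups and the stereocentre of 9 is lost on elimination. Regiocontrol is needed twice and the substrate secures it: the allyl group can only go to the single unsubstituted ortho carbon, and the pyran can only close onto the one oxygen that is not a MOM ether, the one between C4a and C8; boron transfer also cannot start before the Claisen shift has uncovered that phenol.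

Step 5
Reactants: 12 3-hydroxybenzaldehyde; 2 chloromethyl methyl ether
Product: 13 3-(methoxymethoxy)benzaldehyde
Conditions: MOMCl, iPr2NEt, CH2Cl2, 0 °C to rt
Reagents that add atoms: chloromethyl methyl ether, COCCl
Why: MOM protection (Williamson-type O-alkylation) of the single phenol should let ring B survive the aryllithium and be unmasked together with the other two ethers at the end.

Step 6
Reactants: 11 5,7-bis(methoxymethoxy)-2,2-dimethyl-8-(3-methylbut-2-en-1-yl)-2H-chromene; 13 3-(methoxymethoxy)benzaldehyde
Product: 15 [5,7-bis(methoxymethoxy)-2,2-dimethyl-8-(3-methylbut-2-en-1-yl)-2H-chromen-6-yl][3-(methoxymethoxy)phenyl]methanol (racemic), via aryllithium 14 (not isolated)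
Conditions: n-BuLi, TMEDA, THF, −20 to 0 °C; then 13, −78 to 0 °C; then H2O
Reagents that add atoms: 3-(methoxymethoxy)benzaldehyde, O=Cc1cccc(OCOC)c1
Why: Directed ortho-metalation should remove C6–H, the only aromatic hydrogen of 11 and flanked by two chelating MOM ethers, and aryllithium 14 then adds 1,2 to aldehyde 13, giving a racemic carbinol centre that is erased in step 7.

Step 7
Reactants: 15 [5,7-bis(methoxymethoxy)-2,2-dimethyl-8-(3-methylbut-2-en-1-yl)-2H-chromen-6-yl][3-(methoxymethoxy)phenyl]methanol
Product: 16 [5,7-bis(methoxymethoxy)-2,2-dimethyl-8-(3-methylbut-2-en-1-yl)-2H-chromen-6-yl][3-(methoxymethoxy)phenyl]methanone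
Conditions: Dess–Martin periodinane, pyridine, CH2Cl2, 0 °C to rt
Reagents that add atoms: none
Why: Dess–Martin oxidation should convert the hindered diaryl carbinol into the benzophenone under buffered conditions that spare both alkenes and the MOM acetals.

Step 8
Reactants: 16 [5,7-bis(methoxymethoxy)-2,2-dimethyl-8-(3-methylbut-2-en-1-yl)-2H-chromen-6-yl][3-(methoxymethoxy)phenyl]methanone
Product: 17 [5,7-dihydroxy-2,2-dimethyl-8-(3-methylbut-2-en-1-yl)-2H-chromen-6-yl](3-hydroxyphenyl)methanone
Conditions: HCl (1 M in MeOH), 40 °C
Reagents that add atoms: none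
Why: Acid-catalysed transacetalisation to methanol should remove all three MOM ethers (the two ortho to the ketone fastest, helped by chelation) at a temperature mild enough that the prenyl group does not add to the neighbouring phenol.

**Compound list**
1 | 2,4,6-trihydroxybenzaldehyde | O=Cc1c(O)cc(O)cc1O | starting material
2 | chloromethyl methyl ether | COCCl | starting material
3 | 2-hydroxy-4,6-bis(methoxymethoxy)benzaldehyde | O=Cc1c(O)cc(OCOC)cc1OCOC | intermediate
4 | 3-chloro-3-methylbut-1-yne | C#CC(C)(C)Cl | starting material
5 | 2,4-bis(methoxymethoxy)-6-[(2-methylbut-3-yn-2-yl)oxy]benzaldehyde | O=Cc1c(OC(C)(C)C#C)cc(OCOC)cc1OCOC | intermediate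
6 | 2,4-bis(methoxymethoxy)-6-[(2-methylbut-3-en-2-yl)oxy]benzaldehyde | O=Cc1c(OC(C)(C)C=C)cc(OCOC)cc1OCOC | intermediate
7 | (2-methylprop-1-en-1-yl)boronic acid | CC(C)=CB(O)O | starting material
8 | 2-hydroxy-4,6-bis(methoxymethoxy)-3-(3-methylbut-2-en-1-yl)benzaldehyde | O=Cc1c(O)c(CC=C(C)C)c(OCOC)cc1OCOC | intermediate
9 | 2-[1-(dibenzylamino)-3-methylbut-2-en-1-yl]-3,5-bis(methoxymethoxy)-6-(3-methylbut-2-en-1-yl)phenol (racemic) | CC(C)=CC(N(Cc1ccccc1)Cc1ccccc1)c1c(O)c(CC=C(C)C)c(OCOC)cc1OCOC | intermediate
10 | (6Z)-3,5-bis(methoxymethoxy)-2-(3-methylbut-2-en-1-yl)-6-(3-methylbut-2-en-1-ylidene)cyclohexa-2,4-dien-1-one (the geometry that closes) | CC(C)=C/C=C1\C(=O)C(CC=C(C)C)=C(OCOC)C=C1OCOC | intermediate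
11 | 5,7-bis(methoxymethoxy)-2,2-dimethyl-8-(3-methylbut-2-en-1-yl)-2H-chromene | CC(C)=CCc1c(OCOC)cc(OCOC)c2c1OC(C)(C)C=C2 | intermediate
12 | 3-hydroxybenzaldehyde | O=Cc1cccc(O)c1 | starting material
13 | 3-(methoxymethoxy)benzaldehyde | O=Cc1cccc(OCOC)c1 | intermediate
14 | [5,7-bis(methoxymethoxy)-2,2-dimethyl-8-(3-methylbut-2-en-1-yl)-2H-chromen-6-yl]lithium | [Li]c1c(OCOC)c(CC=C(C)C)c2OC(C)(C)C=Cc2c1OCOC | intermediate
15 | [5,7-bis(methoxymethoxy)-2,2-dimethyl-8-(3-methylbut-2-en-1-yl)-2H-chromen-6-yl][3-(methoxymethoxy)phenyl]methanol (racemic) | CC(C)=CCc1c(OCOC)c(C(O)c2cccc(OCOC)c2)c(OCOC)c2c1OC(C)(C)C=C2 | intermediate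
16 | [5,7-bis(methoxymethoxy)-2,2-dimethyl-8-(3-methylbut-2-en-1-yl)-2H-chromen-6-yl][3-(methoxymethoxy)phenyl]methanone | CC(C)=CCc1c(OCOC)c(C(=O)c2cccc(OCOC)c2)c(OCOC)c2c1OC(C)(C)C=C2 | intermediate
17 | [5,7-dihydroxy-2,2-dimethyl-8-(3-methylbut-2-en-1-yl)-2H-chromen-6-yl](3-hydroxyphenyl)methanone | CC(C)=CCc1c(O)c(C(=O)c2cccc(O)c2)c(O)c2c1OC(C)(C)C=C2 | target

**Totals and risks**

Total step count: 8. Longest linear sequence: 7 steps (steps 1, 2, 3, 4, 6, 7, 8).

Steps most likely to fail:

Step 4. The tertiary allyl ether may ionise and lose its C5 unit before the sigmatropic shift. Alkenyl transfer may also stall at the hindered, electron-rich iminium ion while the boronic acid protodeboronates. The fallback sets out from 6 and returns at 11, replacing the boron/amine cascade by organomagnesium addition and dehydrative ring closure. Compound 6 is heated alone in PhMe and the Claisen product 8 is isolated. Treatment of 8 with Me2C=CHMgBr (2.2 equiv, THF, 0 °C) should give 2-(1-hydroxy-3-methylbut-2-en-1-yl)-3,5-bis(methoxymethoxy)-6-(3-methylbut-2-en-1-yl)phenol F1; the first equivalent forms the magnesium phenoxide and the second adds to the aldehyde. Warming F1 with PPTS (cat.) in PhMe should dehydrate the benzylic-allylic alcohol to ortho-quinone methide 10, which closes to 11.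

Step 6. The base may remove a benzylic-allylic proton of the prenyl group instead of the ring C6–H. The fallback sets out from 11 and returns at 14, replacing deprotonation by halogenation and halogen–metal exchange. Electrophilic bromination of the only free ring position with NBS (MeCN, −30 °C, in the dark) should give 6-bromo-5,7-bis(methoxymethoxy)-2,2-dimethyl-8-(3-methylbut-2-en-1-yl)-2H-chromene F2. Bromine–lithium exchange with n-BuLi (THF, −78 °C), which is faster than any deprotonation, should give aryllithium 14, and the route continues with the addition to 13.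

Step 2. O-Alkylation of the hydrogen-bonded phenoxide may be slow while the tertiary chloride is lost by elimination. The fallback sets out from 3 and returns at 6, using palladium-catalysed decarboxylative allylic etherification (Tsuji–Trost) instead of propargylation and reduction. 2-Methylbut-3-en-2-ol is converted (n-BuLi, Boc2O, THF) into tert-butyl 2-methylbut-3-en-2-yl carbonate F3. Compound 3 with F3 and Pd(PPh3)4 (THF, 0 °C) should give 6 directly, by attack of the phenoxide at the more substituted end of the 1,1-dimethylallyl palladium intermediate. Step 3 is then not needed.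

**Further compounds**
F1 | step 4 | 2-(1-hydroxy-3-methylbut-2-en-1-yl)-3,5-bis(methoxymethoxy)-6-(3-methylbut-2-en-1-yl)phenol (racemic) | CC(C)=CC(O)c1c(O)c(CC=C(C)C)c(OCOC)cc1OCOC
F2 | step 6 | 6-bromo-5,7-bis(methoxymethoxy)-2,2-dimethyl-8-(3-methylbut-2-en-1-yl)-2H-chromene | CC(C)=CCc1c(OCOC)c(Br)c(OCOC)c2c1OC(C)(C)C=C2
F3 | step 2 | tert-butyl 2-methylbut-3-en-2-yl carbonate | C=CC(C)(C)OC(=O)OC(C)(C)C
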